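**Retrosynthetic overview** (cyclohexane locants C1′–C6′ and oxane locants C2–C6 are those of the target name; C1′ is bonded to oxane C2, C3′ is CHBr, C4′ is C(CH3)Cl)
1. Caespitol ⇒ silyl ether 35 ⇒ cyclohexanone 23: C3′–Br by SN2 inversion of an axial alcohol; C4′ by α-chlorination, then axial C-methylation of the α-chloro ketimine anion.
2. Oxane ring (formed second) ⇒ 6-endo bromoetherification of the tertiary alcohol onto the prenyl alkene of ketone 21.
3. Cyclohexane ring (formed first, together with a temporary oxasilinane ring) ⇒ intramolecular Diels–Alder reaction that makes C1′–C6′ and C4′–C5′ at once: a 2-ethoxy-1,3-diene on the future oxane C2, and a vinylsilane (ethylene equivalent) bound as silyl ether to the future C3 oxygen.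
4. Enabling feature: the C3 hydroxyl is separated from C1′ only by the quaternary C2, so an O–Si tether closes a six-membered 1,2-oxasilinane over O–C3–C2–C1′–C6′–Si; C5′–C6′ is an unsubstituted CH2–CH2 unit and C3′ carries a heteroatom (enol ether → ketone).
5. Diene diol 12 ⇒ Sharpless epoxidation of (2Z)-3-methylpent-2-en-4-yn-1-ol, Payne rearrangement/cuprate opening, hydrostannation–iodination, Stille coupling.

Key step: step 6

Remark: 25 and 28 are carried as mixtures of epimers at the chlorinated carbon; this centre is made planar again in step 12.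

Step 1
Reactants: 1 (2Z)-3-methylpent-2-en-4-yn-1-ol; 2 tert-butyl hydroperoxide
Product: 3 [(2S,3R)-3-ethynyl-3-methyloxiran-2-yl]methanol
Conditions: Ti(OiPr)4 (10 mol %), L-(+)-diethyl tartrate (12 mol %), 2 (in decane), 4 Å MS, CH2Cl2, −20 °C
Reagents that add atoms: tert-butyl hydroperoxide, CC(C)(C)OO
Why: Sharpless asymmetric epoxidation of a 3,3-disubstituted (nerol-type) allylic alcohol, in which the L-(+)-tartrate catalyst delivers oxygen to the face that gives the (2S)-epoxide, so both epoxide carbons are set by reagent control and the alkyne is untouched.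

Step 2
Reactants: 3 [(2S,3R)-3-ethynyl-3-methyloxiran-2-yl]methanol; 4 (2-methylprop-1-en-1-yl)magnesium bromide
Product: 6 (3R,4R)-3,7-dimethyloct-6-en-1-yne-3,4-diol, via terminal epoxide 5 (not isolated)
Conditions: n-BuLi (2.05 equiv), LiCl, THF, −78 to 0 °C; then 4 (3 equiv), CuI (10 mol %), −30 to 0 °C; aq. NH4Cl
Reagents that add atoms: (2-methylprop-1-en-1-yl)magnesium bromide, CC(C)=C[Mg]Br
Why: Payne rearrangement of the lithium alkoxide moves the epoxide to the chain terminus with inversion at the secondary carbon, and copper-catalysed Grignard opening of this more reactive terminal epoxide at CH2 installs the prenyl terminus, while the acetylide anion shields the alkyne side from SN2′ attack.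

Step 3
Reactants: 6 (3R,4R)-3,7-dimethyloct-6-en-1-yne-3,4-diol; 7 tributyltin hydride; 8 iodine
Product: 10 (1E,3R,4R)-1-iodo-3,7-dimethylocta-1,6-diene-3,4-diol, via vinylstannane 9 (not isolated)
Conditions: 7 (1.2 equiv), PdCl2(PPh3)2 (2 mol %), THF, 0 °C; then 8 (1.0 equiv), CH2Cl2, −78 °C
Reagents that add atoms: iodine, II
Why: Palladium-catalysed syn hydrostannation puts tin on the unhindered alkyne terminus to give the (E)-vinylstannane, and iododestannylation occurs with retention and much faster than any reaction of iodine with the trisubstituted alkene.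

Step 4
Reactants: 10 (1E,3R,4R)-1-iodo-3,7-dimethylocta-1,6-diene-3,4-diol; 11 tributyl(1-ethoxyethenyl)stannane
Product: 12 (3E,5R,6R)-2-ethoxy-5,9-dimethyldeca-1,3,8-triene-5,6-diol
Conditions: Pd(PPh3)4 (5 mol %), CuI (10 mol %), CsF (2 equiv), DMF, 45 °C; Et3N-deactivated silica
Reagents that add atoms: tributyl(1-ethoxyethenyl)stannane, CCOC(=C)[Sn](CCCC)(CCCC)CCCC
Why: Stille coupling with retention of the (E)-geometry gives the 2-ethoxy-1,3-diene, an enol ether that tolerates fluoride and base and later unveils the ring ketone.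

Step 5
Reactants: 12 (3E,5R,6R)-2-ethoxy-5,9-dimethyldeca-1,3,8-triene-5,6-diol; 13 chloro(ethenyl)dimethylsilane; 14 1-(trimethylsilyl)imidazole
Product: 15 (3E,5R,6R)-6-{[ethenyl(dimethyl)silyl]oxy}-2-ethoxy-5,9-dimethyl-5-[(trimethylsilyl)oxy]deca-1,3,8-triene
Conditions: 13 (1.05 equiv), imidazole, CH2Cl2, −20 °C; then 14 (1.5 equiv), 23 °C
Reagents that add atoms: chloro(ethenyl)dimethylsilane, C=C[Si](C)(C)Cl; 1-(trimethylsilyl)imidazole, C[Si](C)(C)n1ccnc1
Why: Chemoselective O-silylation, in which the small chlorosilane reacts first at the secondary hydroxyl and the strong silyl donor then caps the tertiary hydroxyl, which prevents silyl migration during the thermolysis.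

Step 6
Reactants: 15 (3E,5R,6R)-6-{[ethenyl(dimethyl)silyl]oxy}-2-ethoxy-5,9-dimethyl-5-[(trimethylsilyl)oxy]deca-1,3,8-triene
Product: 16 (3R,4R,4aS,8aR)-6-ethoxy-1,1,4-trimethyl-3-(3-methylbut-2-en-1-yl)-4-[(trimethylsilyl)oxy]-3,4,4a,7,8,8a-hexahydro-1H-2,1-benzoxasiline (trans-fused)
Conditions: toluene (0.01 M), BHT, N,O-bis(trimethylsilyl)acetamide (5 mol %), sealed tube, 180 °C
Reagents that add atoms: none
Why: Concerted thermal [4+2] cycloaddition (intramolecular Diels–Alder) between the 2-ethoxy-1,3-diene and the silicon-bound vinyl group, whose terminal CH2 bonds to the nucleophilic CH2 terminus of the diene and whose silicon-bearing carbon bonds to the diene carbon next to the quaternary carbinol. The closest known reaction type is the temporary silicon-tethered Diels–Alder reaction of vinylsilyl ethers of dienols, in which the vinylsilane acts as an ethylene equivalent. Two rings close: the cyclohexene by the cycloaddition itself and the six-membered 1,2-oxasilinane through a chair-like four-atom tether, expected mainly as the trans-fused junction. The new ring stereocentre next to the quaternary carbon is controlled by that chair, which keeps the prenyl-bearing CH2 and the methyl group equatorial and places the small silyloxy group axial and eclipsed with the diene (least 1,3-allylic strain), so that the dienophile adds to the diene face that gives the cyclohexyl configuration of the target; the silicon-bearing stereocentre is erased in step 7, so either junction converges. The step needs regio-, chemo- and facial selectivity: regiochemistry is enforced by the tether and matches the polarisation of both partners, the trisubstituted prenyl alkene is too hindered and unactivated to compete, and the silylating scavenger protects the enol ether from traces of acid.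

Step 7
Reactants: 16 (3R,4R,4aS,8aR)-6-ethoxy-1,1,4-trimethyl-3-(3-methylbut-2-en-1-yl)-4-[(trimethylsilyl)oxy]-3,4,4a,7,8,8a-hexahydro-1H-2,1-benzoxasiline
Product: 17 (2R,3R)-2-[(1S)-3-ethoxycyclohex-2-en-1-yl]-6-methylhept-5-ene-2,3-diol
Conditions: Bu4NF (5 equiv), DMF, 75 °C
Reagents that add atoms: none
Why: Fluoride opens the siloxane and the alkoxide-bearing fluorosilicate undergoes protodesilylation of the ring C–Si bond (removal of the temporary silicon connection), while the trimethylsilyl ether is cleaved and the base-stable enol ether is kept.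

Step 8
Reactants: 17 (2R,3R)-2-[(1S)-3-ethoxycyclohex-2-en-1-yl]-6-methylhept-5-ene-2,3-diol; 18 tert-butyl(chloro)dimethylsilane
Product: 19 (2R,3R)-3-{[tert-butyl(dimethyl)silyl]oxy}-2-[(1S)-3-ethoxycyclohex-2-en-1-yl]-6-methylhept-5-en-2-ol
Conditions: 18 (1.5 equiv), imidazole, DMF, 40 °C
Reagents that add atoms: tert-butyl(chloro)dimethylsilane, CC(C)(C)[Si](C)(C)Cl
Why: Silyl ether formation at the secondary alcohol, the tertiary one being unreactive, leaves one free hydroxyl for the later etherification.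

Step 9
Reactants: 19 (2R,3R)-3-{[tert-butyl(dimethyl)silyl]oxy}-2-[(1S)-3-ethoxycyclohex-2-en-1-yl]-6-methylhept-5-en-2-ol; 20 water
Product: 21 (3S)-3-[(2R,3R)-3-{[tert-butyl(dimethyl)silyl]oxy}-2-hydroxy-6-methylhept-5-en-2-yl]cyclohexan-1-one
Conditions: pyridinium p-toluenesulfonate (5 mol %), acetone–H2O (10:1), 0 to 23 °C
Reagents that add atoms: water, O
Why: Mild acid hydrolysis of the enol ether gives the ketone, and with only one free hydroxyl no bridged ketal can form.

Step 10
Reactants: 21 (3S)-3-[(2R,3R)-3-{[tert-butyl(dimethyl)silyl]oxy}-2-hydroxy-6-methylhept-5-en-2-yl]cyclohexan-1-one; 22 2,4,4,6-tetrabromocyclohexa-2,5-dien-1-one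
Product: 23 (3S)-3-[(2R,3R,5R)-5-bromo-3-{[tert-butyl(dimethyl)silyl]oxy}-2,6,6-trimethyloxan-2-yl]cyclohexan-1-one
Conditions: 22 (1.05 equiv), CH2Cl2–MeNO2, −20 °C
Reagents that add atoms: 2,4,4,6-tetrabromocyclohexa-2,5-dien-1-one, O=C1C(Br)=CC(Br)(Br)C=C1Br
Why: Bromonium-induced 6-endo etherification, with Markovnikov attack of the tertiary hydroxyl anti to bromine, should proceed through the chair that has bromine and the cyclohexyl group equatorial and the silyloxy group axial, the arrangement that avoids a 1,3-diaxial clash between the ring substituent and the new gem-dimethyl carbon, and so sets the C5 bromide.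

Step 11
Reactants: 23 (3S)-3-[(2R,3R,5R)-5-bromo-3-{[tert-butyl(dimethyl)silyl]oxy}-2,6,6-trimethyloxan-2-yl]cyclohexan-1-one; 24 4-methylbenzenesulfonyl chloride
Product: 25 (5S)-5-[(2R,3R,5R)-5-bromo-3-{[tert-butyl(dimethyl)silyl]oxy}-2,6,6-trimethyloxan-2-yl]-2-chlorocyclohexan-1-one (both epimers at C2)
Conditions: LiN(i-Pr)2 (1.1 equiv), THF, −78 °C; then 24 (1.1 equiv), −78 to 0 °C
Reagents that add atoms: 4-methylbenzenesulfonyl chloride, Cc1ccc(cc1)S(=O)(=O)Cl
Why: Kinetic deprotonation takes the α-CH2 remote from the substituted ring carbon and the lithium enolate is chlorinated by the sulfonyl chloride (electrophilic α-chlorination of an enolate).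

Step 12
Reactants: 25 (5S)-5-[(2R,3R,5R)-5-bromo-3-{[tert-butyl(dimethyl)silyl]oxy}-2,6,6-trimethyloxan-2-yl]-2-chlorocyclohexan-1-one; 26 propan-2-amine; 27 iodomethane; 20 water
Product: 30 (2S,5S)-5-[(2R,3R,5R)-5-bromo-3-{[tert-butyl(dimethyl)silyl]oxy}-2,6,6-trimethyloxan-2-yl]-2-chloro-2-methylcyclohexan-1-one, via chloro ketimine 28 (not isolated), via methylated ketimine 29 (not isolated)
Conditions: 26 (5 equiv), TiCl4 (0.6 equiv), Et2O, 0 to 23 °C; filter, concentrate; LiN(i-Pr)2 (1.1 equiv), THF, 0 °C; 27 (1.5 equiv); then aq. oxalic acid–Et2O, 23 °C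
Reagents that add atoms: iodomethane, CI; water, O
Why: Alkylation of an α-chloro ketimine anion: deprotonation at the chlorinated carbon gives the 3-chloro-1-azaallyl anion, which is C-methylated along the axial trajectory of the chair with the large ring substituent equatorial, so methyl enters axial (cis to that substituent) and chlorine becomes equatorial, and hydrolysis returns the ketone.

Step 13
Reactants: 30 (2S,5S)-5-[(2R,3R,5R)-5-bromo-3-{[tert-butyl(dimethyl)silyl]oxy}-2,6,6-trimethyloxan-2-yl]-2-chloro-2-methylcyclohexan-1-one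
Product: 31 (1R,2S,5S)-5-[(2R,3R,5R)-5-bromo-3-{[tert-butyl(dimethyl)silyl]oxy}-2,6,6-trimethyloxan-2-yl]-2-chloro-2-methylcyclohexan-1-ol
Conditions: LiBH(s-Bu)3 (1.2 equiv), THF, −78 °C; H2O
Reagents that add atoms: none
Why: Ketone reduction by a bulky hydride from the equatorial direction gives the axial alcohol, which is cis to chlorine and so cannot close to an epoxide.

Step 14
Reactants: 31 (1R,2S,5S)-5-[(2R,3R,5R)-5-bromo-3-{[tert-butyl(dimethyl)silyl]oxy}-2,6,6-trimethyloxan-2-yl]-2-chloro-2-methylcyclohexan-1-ol; 32 trifluoromethanesulfonic anhydride; 33 tetrabutylammonium bromide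
Product: 35 tert-butyl({(2R,3R,5R)-5-bromo-2-[(1S,3S,4S)-3-bromo-4-chloro-4-methylcyclohexyl]-2,6,6-trimethyloxan-3-yl}oxy)dimethylsilane, via triflate 34 (not isolated)
Conditions: 32 (1.3 equiv), pyridine, CH2Cl2, −20 °C; then 33 (3 equiv), toluene, 0 to 40 °C
Reagents that add atoms: tetrabutylammonium bromide, [Br-].CCCC[N+](CCCC)(CCCC)CCCC
Why: Sulfonate formation and SN2 displacement by bromide with inversion turn the axial alcohol into the equatorial bromide, the β-chlorine disfavouring ionisation and not being antiperiplanar to the leaving group.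

Step 15
Reactants: 35 tert-butyl({(2R,3R,5R)-5-bromo-2-[(1S,3S,4S)-3-bromo-4-chloro-4-methylcyclohexyl]-2,6,6-trimethyloxan-3-yl}oxy)dimethylsilane
Product: 36 caespitol, (2R,3R,5R)-5-bromo-2-[(1S,3S,4S)-3-bromo-4-chloro-4-methylcyclohexyl]-2,6,6-trimethyloxan-3-ol
Conditions: HF·pyridine, pyridine–THF, 0 to 23 °C
Reagents that add atoms: none
Why: Acidic fluoride cleavage of the silyl ether leaves the alkyl halides untouched.

**Compound list**
1 | (2Z)-3-methylpent-2-en-4-yn-1-ol | OC/C=C(/C)C#C | starting material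
2 | tert-butyl hydroperoxide | CC(C)(C)OO | starting material
3 | [(2S,3R)-3-ethynyl-3-methyloxiran-2-yl]methanol | O1[C@](C)(C#C)[C@@H]1CO | intermediate
4 | (2-methylprop-1-en-1-yl)magnesium bromide | CC(C)=C[Mg]Br | starting material
5 | (2R)-2-[(2R)-oxiran-2-yl]but-3-yn-2-ol (present as its lithium salt) | O[C@](C)(C#C)[C@H]1CO1 | intermediate
6 | (3R,4R)-3,7-dimethyloct-6-en-1-yne-3,4-diol | O[C@](C)(C#C)[C@H](O)CC=C(C)C | intermediate
7 | tributyltin hydride | CCCC[SnH](CCCC)CCCC | starting material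
8 | iodine | II | starting material
9 | (1E,3R,4R)-3,7-dimethyl-1-(tributylstannyl)octa-1,6-diene-3,4-diol | O[C@](C)(/C=C/[Sn](CCCC)(CCCC)CCCC)[C@H](O)CC=C(C)C | intermediate
10 | (1E,3R,4R)-1-iodo-3,7-dimethylocta-1,6-diene-3,4-diol | O[C@](C)(/C=C/I)[C@H](O)CC=C(C)C | intermediate
11 | tributyl(1-ethoxyethenyl)stannane | CCOC(=C)[Sn](CCCC)(CCCC)CCCC | starting material
12 | (3E,5R,6R)-2-ethoxy-5,9-dimethyldeca-1,3,8-triene-5,6-diol | O[C@](C)(/C=C/C(=C)OCC)[C@H](O)CC=C(C)C | intermediate
13 | chloro(ethenyl)dimethylsilane | C=C[Si](C)(C)Cl | starting material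
14 | 1-(trimethylsilyl)imidazole | C[Si](C)(C)n1ccnc1 | starting material
15 | (3E,5R,6R)-6-{[ethenyl(dimethyl)silyl]oxy}-2-ethoxy-5,9-dimethyl-5-[(trimethylsilyl)oxy]deca-1,3,8-triene | C[Si](C)(C)O[C@](C)(/C=C/C(=C)OCC)[C@H](O[Si](C)(C)C=C)CC=C(C)C | intermediate
16 | (3R,4R,4aS,8aR)-6-ethoxy-1,1,4-trimethyl-3-(3-methylbut-2-en-1-yl)-4-[(trimethylsilyl)oxy]-3,4,4a,7,8,8a-hexahydro-1H-2,1-benzoxasiline | C[Si](C)(C)O[C@]1(C)[C@@H]2C=C(OCC)CC[C@H]2[Si](C)(C)O[C@@H]1CC=C(C)C | intermediate
17 | (2R,3R)-2-[(1S)-3-ethoxycyclohex-2-en-1-yl]-6-methylhept-5-ene-2,3-diol | O[C@](C)([C@H]2CCCC(OCC)=C2)[C@H](O)CC=C(C)C | intermediate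
18 | tert-butyl(chloro)dimethylsilane | CC(C)(C)[Si](C)(C)Cl | starting material
19 | (2R,3R)-3-{[tert-butyl(dimethyl)silyl]oxy}-2-[(1S)-3-ethoxycyclohex-2-en-1-yl]-6-methylhept-5-en-2-ol | O[C@](C)([C@H]2CCCC(OCC)=C2)[C@H](O[Si](C)(C)C(C)(C)C)CC=C(C)C | intermediate
20 | water | O | starting material
21 | (3S)-3-[(2R,3R)-3-{[tert-butyl(dimethyl)silyl]oxy}-2-hydroxy-6-methylhept-5-en-2-yl]cyclohexan-1-one | O[C@](C)([C@H]2CCCC(=O)C2)[C@H](O[Si](C)(C)C(C)(C)C)CC=C(C)C | intermediate
22 | 2,4,4,6-tetrabromocyclohexa-2,5-dien-1-one | O=C1C(Br)=CC(Br)(Br)C=C1Br | starting material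
23 | (3S)-3-[(2R,3R,5R)-5-bromo-3-{[tert-butyl(dimethyl)silyl]oxy}-2,6,6-trimethyloxan-2-yl]cyclohexan-1-one | CC1(C)O[C@](C)([C@H]2CCCC(=O)C2)[C@H](O[Si](C)(C)C(C)(C)C)C[C@H]1Br | intermediate
24 | 4-methylbenzenesulfonyl chloride | Cc1ccc(cc1)S(=O)(=O)Cl | starting material
25 | (5S)-5-[(2R,3R,5R)-5-bromo-3-{[tert-butyl(dimethyl)silyl]oxy}-2,6,6-trimethyloxan-2-yl]-2-chlorocyclohexan-1-one (both epimers at C2) | CC1(C)O[C@](C)([C@H]2CCC(Cl)C(=O)C2)[C@H](O[Si](C)(C)C(C)(C)C)C[C@H]1Br | intermediate
26 | propan-2-amine | CC(C)N | starting material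
27 | iodomethane | CI | starting material
28 | (5S)-5-[(2R,3R,5R)-5-bromo-3-{[tert-butyl(dimethyl)silyl]oxy}-2,6,6-trimethyloxan-2-yl]-2-chloro-N-(propan-2-yl)cyclohexan-1-imine (both epimers at C2) | CC1(C)O[C@](C)([C@H]2CCC(Cl)C(=NC(C)C)C2)[C@H](O[Si](C)(C)C(C)(C)C)C[C@H]1Br | intermediate
29 | (2S,5S)-5-[(2R,3R,5R)-5-bromo-3-{[tert-butyl(dimethyl)silyl]oxy}-2,6,6-trimethyloxan-2-yl]-2-chloro-2-methyl-N-(propan-2-yl)cyclohexan-1-imine | CC1(C)O[C@](C)([C@H]2CC[C@](C)(Cl)C(=NC(C)C)C2)[C@H](O[Si](C)(C)C(C)(C)C)C[C@H]1Br | intermediate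
30 | (2S,5S)-5-[(2R,3R,5R)-5-bromo-3-{[tert-butyl(dimethyl)silyl]oxy}-2,6,6-trimethyloxan-2-yl]-2-chloro-2-methylcyclohexan-1-one | CC1(C)O[C@](C)([C@H]2CC[C@](C)(Cl)C(=O)C2)[C@H](O[Si](C)(C)C(C)(C)C)C[C@H]1Br | intermediate
31 | (1R,2S,5S)-5-[(2R,3R,5R)-5-bromo-3-{[tert-butyl(dimethyl)silyl]oxy}-2,6,6-trimethyloxan-2-yl]-2-chloro-2-methylcyclohexan-1-ol | CC1(C)O[C@](C)([C@H]2CC[C@](C)(Cl)[C@H](O)C2)[C@H](O[Si](C)(C)C(C)(C)C)C[C@H]1Br | intermediate
32 | trifluoromethanesulfonic anhydride | O=S(=O)(OS(=O)(=O)C(F)(F)F)C(F)(F)F | starting material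
33 | tetrabutylammonium bromide | [Br-].CCCC[N+](CCCC)(CCCC)CCCC | starting material
34 | (1R,2S,5S)-5-[(2R,3R,5R)-5-bromo-3-{[tert-butyl(dimethyl)silyl]oxy}-2,6,6-trimethyloxan-2-yl]-2-chloro-2-methylcyclohexyl trifluoromethanesulfonate | CC1(C)O[C@](C)([C@H]2CC[C@](C)(Cl)[C@H](OS(=O)(=O)C(F)(F)F)C2)[C@H](O[Si](C)(C)C(C)(C)C)C[C@H]1Br | intermediate
35 | tert-butyl({(2R,3R,5R)-5-bromo-2-[(1S,3S,4S)-3-bromo-4-chloro-4-methylcyclohexyl]-2,6,6-trimethyloxan-3-yl}oxy)dimethylsilane | CC1(C)O[C@](C)([C@H]2CC[C@](C)(Cl)[C@@H](Br)C2)[C@H](O[Si](C)(C)C(C)(C)C)C[C@H]1Br | intermediate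
36 | caespitol, (2R,3R,5R)-5-bromo-2-[(1S,3S,4S)-3-bromo-4-chloro-4-methylcyclohexyl]-2,6,6-trimethyloxan-3-ol | CC1(C)O[C@](C)([C@H]2CC[C@](C)(Cl)[C@@H](Br)C2)[C@H](O)C[C@H]1Br | target

Total step count: 15. Longest linear sequence: 15 steps (from 1).

**Steps most likely to fail**

Step 6. The diene and the vinylsilane are both unactivated, so the cycloaddition may be slower than decomposition of the enol ether, silyl migration, or cycloaddition onto the prenyl alkene, and the facial selectivity may be low. Fallback: starting from 12, an intermolecular Diels–Alder reaction with phenyl vinyl sulfone (toluene, 110 °C) should place the sulfonyl group on the ring carbon next to the stereogenic ring carbon (para to the ethoxy group) and give the sulfone cycloadduct F1. Reductive desulfonylation with sodium amalgam (6% Na in Hg, Na2HPO4, MeOH, −20 °C) then returns to the route at 17, without steps 5 to 7. Facial selectivity then rests on the allylic stereocentre alone.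

Step 12. The TiCl4-mediated imine formation may cost the silyl ether or eliminate HCl, and deprotonation at the other α-carbon would lead to Favorskii-type loss of chloride. Fallback: starting from 25, a second chlorination (LiN(i-Pr)2, then 4-methylbenzenesulfonyl chloride) gives the 2,2-dichloro ketone F2. Me2CuLi (THF, −78 °C) removes one chlorine by halogen–metal exchange and generates the α-chloro enolate without any base, and iodomethane then methylates it on the axial face. The sequence returns to the route at 30.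

Step 14. E2 elimination towards the ring CH2, or ionisation with methyl migration, may win over substitution at the hindered carbinol carbon. Fallback: a bromonium route that starts from 23. Methylation (LiN(i-Pr)2, iodomethane) gives the 2-methyl ketone F3; trifluoromethanesulfonic anhydride with 2,6-di-tert-butyl-4-methylpyridine gives the more substituted enol triflate F4; reduction (Pd(OAc)2, PPh3, Bu3N, HCO2H, DMF, 60 °C) gives the 1-methylcyclohexene F5. Anti addition of BrCl (N-bromosuccinimide, Me3SiCl, CH2Cl2, −78 °C), with chloride opening the bromonium ion at the tertiary carbon, returns to the route at 35. The trans-diaxial adduct is expected to predominate, so 35 would be the minor isomer and would have to be separated; this fallback costs material.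

Further compounds
F1 | step 6 | (2R,3R)-2-[3-ethoxy-6-(phenylsulfonyl)cyclohex-2-en-1-yl]-6-methylhept-5-ene-2,3-diol (ring C1 as in 17, sulfonyl carbon as a mixture) | O[C@](C)([C@H]2C(S(=O)(=O)c3ccccc3)CCC(OCC)=C2)[C@H](O)CC=C(C)C
F2 | step 12 | (5S)-5-[(2R,3R,5R)-5-bromo-3-{[tert-butyl(dimethyl)silyl]oxy}-2,6,6-trimethyloxan-2-yl]-2,2-dichlorocyclohexan-1-one | CC1(C)O[C@](C)([C@H]2CCC(Cl)(Cl)C(=O)C2)[C@H](O[Si](C)(C)C(C)(C)C)C[C@H]1Br
F3 | step 14 | (5S)-5-[(2R,3R,5R)-5-bromo-3-{[tert-butyl(dimethyl)silyl]oxy}-2,6,6-trimethyloxan-2-yl]-2-methylcyclohexan-1-one (both epimers at C2) | CC1(C)O[C@](C)([C@H]2CCC(C)C(=O)C2)[C@H](O[Si](C)(C)C(C)(C)C)C[C@H]1Br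
F4 | step 14 | (5S)-5-[(2R,3R,5R)-5-bromo-3-{[tert-butyl(dimethyl)silyl]oxy}-2,6,6-trimethyloxan-2-yl]-2-methylcyclohex-1-en-1-yl trifluoromethanesulfonate | CC1(C)O[C@](C)([C@H]2CCC(C)=C(OS(=O)(=O)C(F)(F)F)C2)[C@H](O[Si](C)(C)C(C)(C)C)C[C@H]1Br
F5 | step 14 | tert-butyl({(2R,3R,5R)-5-bromo-2,6,6-trimethyl-2-[(1S)-4-methylcyclohex-3-en-1-yl]oxan-3-yl}oxy)dimethylsilane | CC1(C)O[C@](C)([C@H]2CCC(C)=CC2)[C@H](O[Si](C)(C)C(C)(C)C)C[C@H]1Br
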